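**Plan**

- Retrosynthesis cuts, in order: the C10–O stearate bond; C10–C11 (Grignard addition to a C9 aldehyde); C9–C10 together with the C9–H bond (dithiane anion added to a C9 lactone carbonyl, then silane reduction); the C9 carbonyl back to a ring CH2; and last the ring bonds O–C9 and C8–C9.
- Enabling feature: ring atoms C6 (pentyl, ring O), C7 (OH) and the unsubstituted C8 are the two oxirane carbons and the carbinol carbon of cis-2,3-epoxyoctan-1-ol. The tetrahydrofuran lacks only C9, one carbon bonded to the C6 oxygen and to C8, which a sulfoxonium methylide can supply.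
- Forward: epoxidation, then the ylide cascade closes the tetrahydrofuran (the only ring) in step 2. C9 is then oxidised to the lactone, C10 is attached, the C11–C19 chain is joined, and stearoylation and desilylation finish the route.
- Stereochemistry: C6 and C7 come from the Sharpless epoxidation (C7 inverted once in the Payne step). C9 comes from inside-face hydride delivery to the ring oxocarbenium ion under control of the C7 silyloxy group. C10 comes from chelation-controlled Grignard addition.

Key step: step 2

Remark: carbons are numbered along the C19 chain from the pentyl methyl (C1) to the alkene terminus (C19); the ring oxygen bridges C6 and C9. The target is (6S,7S,9R,10R), with a cis C6/C7 pair, a 2,5-trans ring and a threo C9/C10 pair. The enantiomeric purity of 2 should be checked before it is carried on, because cis-allylic alcohols are the less selective substrate class in this epoxidation.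

**Step 1**
Reactants: 1 (Z)-oct-2-en-1-ol
Product: 2 [(2R,3S)-3-pentyloxiran-2-yl]methanol
Conditions: Ti(OiPr)4 (10 mol %), D-(−)-diethyl tartrate (14 mol %), t-BuOOH, 4 Å MS, CH2Cl2, −15 °C
Reagents that add atoms: tert-butyl hydroperoxide, CC(C)(C)OO
Why: Katsuki–Sharpless asymmetric epoxidation, in which the titanium tartrate complex binds the allylic hydroxyl and the D-(−)-tartrate directs oxygen to the alkene face that gives the (2R,3S)-cis-epoxide, fixing C6 (S) and C7 (still R, to be inverted in step 2).

**Step 2**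
Reactants: 2 [(2R,3S)-3-pentyloxiran-2-yl]methanol; 3 trimethylsulfoxonium iodide
Product: 7 (2S,3S)-2-pentyltetrahydrofuran-3-ol, via dimethylsulfoxonium methylide 4 (not isolated), via terminal epoxy alcohol 5 (not isolated), via sulfoxonium betaine 6 (not isolated)
Conditions: Me3S(O)I (3 equiv), NaH (3 equiv), DMSO, rt then 85 °C
Reagents that add atoms: none
Why: NaH gives the C8 alkoxide of 2, which opens the oxirane at C7 with inversion (Payne rearrangement) to the terminal epoxide 5; ylide 4 attacks its unhindered C8 (forming C8–C9) to give betaine 6, whose C6 alkoxide displaces dimethyl sulfoxide at C9 (forming O–C9). The closest known reaction type is the sulfoxonium ylide one-carbon homologation of 2,3-epoxy alcohols to 2-substituted tetrahydrofuran-3-ols, an epoxide-opening relative of the Corey–Chaykovsky reaction. The tetrahydrofuran, the only ring formed, closes in a 5-exo-tet mode. The C7 carbinol centre (S) results from the stereospecific SN2 inversion of the Payne step, while C6 keeps its oxygen and configuration, so the cis-epoxide geometry becomes the cis-2-pentyl-3-hydroxy ring. The step needs ylide attack on the rearranged terminal epoxide in preference to the internal one, and five-membered in preference to oxetane closure; the first is secured because the monosubstituted oxirane of the Payne equilibrium is far less hindered and its irreversible opening drains the equilibrium, the second because 5-exo displacement by the C6 alkoxide is faster than 4-exo attack by the C7 alkoxide.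

**Step 3**
Reactants: 7 (2S,3S)-2-pentyltetrahydrofuran-3-ol
Product: 8 tert-butyldimethyl{[(2S,3S)-2-pentyltetrahydrofuran-3-yl]oxy}silane
Conditions: TBSCl, imidazole, DMF, rt
Reagents that add atoms: tert-butyldimethylsilyl chloride, CC(C)(C)[Si](C)(C)Cl
Why: Standard imidazole-promoted silylation of a secondary alcohol masks C7–OH against the oxidation and organometallic steps without touching a stereocentre.

**Step 4**
Reactants: 8 tert-butyldimethyl{[(2S,3S)-2-pentyltetrahydrofuran-3-yl]oxy}silane
Product: 9 (4S,5S)-4-[(tert-butyldimethylsilyl)oxy]-5-pentyldihydrofuran-2(3H)-one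
Conditions: RuCl3·xH2O (cat.), NaIO4, CCl4/MeCN/H2O, rt
Reagents that add atoms: sodium periodate, [Na+].[O-]I(=O)(=O)=O (oxygen passed on through RuO4)
Why: RuO4 oxidation of a cyclic ether to the lactone should take the C9 methylene, since the only other α-C–H (C6) is a methine that is hindered and inductively deactivated by the adjacent silyloxy-bearing carbon.

**Step 5**
Reactants: 9 (4S,5S)-4-[(tert-butyldimethylsilyl)oxy]-5-pentyldihydrofuran-2(3H)-one; 10 1,3-dithiane
Product: 12 (4S,5S)-4-[(tert-butyldimethylsilyl)oxy]-2-(1,3-dithian-2-yl)-5-pentyltetrahydrofuran-2-ol (mixture of anomers), via 2-lithio-1,3-dithiane 11 (not isolated)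
Conditions: 10, n-BuLi, THF, −30 °C; then 9, −78 °C; aq. NH4Cl
Reagents that add atoms: none
Why: Corey–Seebach dithiane anion addition to a lactone stops at the hemiketal stage, and the stabilised, weakly basic carbanion should add to the carbonyl in preference to enolising the β-silyloxy lactone.

**Step 6**
Reactants: 12 (4S,5S)-4-[(tert-butyldimethylsilyl)oxy]-2-(1,3-dithian-2-yl)-5-pentyltetrahydrofuran-2-ol
Product: 13 2-[(2R,4S,5S)-4-[(tert-butyldimethylsilyl)oxy]-5-pentyltetrahydrofuran-2-yl]-1,3-dithiane
Conditions: Et3SiH, BF3·OEt2, CH2Cl2, −78 to −40 °C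
Reagents that add atoms: none
Why: Kishi-type reductive deoxygenation of the hemiketal through the five-membered oxocarbenium ion, where inside attack of the silane on the envelope with the C7 silyloxy group pseudoaxial and the C6 pentyl group pseudoequatorial delivers hydride cis to both and so places the dithianyl group trans (C9 = R).

**Step 7**
Reactants: 13 2-[(2R,4S,5S)-4-[(tert-butyldimethylsilyl)oxy]-5-pentyltetrahydrofuran-2-yl]-1,3-dithiane
Product: 14 (2R,4S,5S)-4-[(tert-butyldimethylsilyl)oxy]-5-pentyltetrahydrofuran-2-carbaldehyde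
Conditions: MeI, CaCO3, MeCN/H2O (9:1), 40 °C; aldehyde used crude
Reagents that add atoms: water, O
Why: S-methylation followed by hydrolysis of the sulfonium intermediate is a standard buffered dithiane cleavage that should release the α-alkoxy aldehyde without epimerising C9 or removing the silyl ether.

**Step 8**
Reactants: 14 (2R,4S,5S)-4-[(tert-butyldimethylsilyl)oxy]-5-pentyltetrahydrofuran-2-carbaldehyde; 15 9-bromonon-1-ene
Product: 17 (1R)-1-[(2R,4S,5S)-4-[(tert-butyldimethylsilyl)oxy]-5-pentyltetrahydrofuran-2-yl]dec-9-en-1-ol, via non-8-en-1-ylmagnesium bromide 16 (not isolated)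
Conditions: 15, Mg, Et2O, rt; then 14, MgBr2·OEt2, CH2Cl2, −78 °C; aq. NH4Cl
Reagents that add atoms: none
Why: Chelation-controlled (Cram chelate) Grignard addition, in which magnesium bridges the aldehyde oxygen and the ring oxygen and the alkyl group enters from the face away from C8, should give the threo carbinol (C10 = R).

**Step 9**
Reactants: 17 (1R)-1-[(2R,4S,5S)-4-[(tert-butyldimethylsilyl)oxy]-5-pentyltetrahydrofuran-2-yl]dec-9-en-1-ol; 18 stearic acid
Product: 19 (1R)-1-[(2R,4S,5S)-4-[(tert-butyldimethylsilyl)oxy]-5-pentyltetrahydrofuran-2-yl]dec-9-en-1-yl octadecanoate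
Conditions: EDC·HCl, DMAP, CH2Cl2, rt
Reagents that add atoms: none
Why: Steglich esterification acylates the only free hydroxyl (C10) at the acyl carbon, so the C10 configuration is retained and C7 stays masked.

**Step 10**
Reactants: 19 (1R)-1-[(2R,4S,5S)-4-[(tert-butyldimethylsilyl)oxy]-5-pentyltetrahydrofuran-2-yl]dec-9-en-1-yl octadecanoate
Product: 20 (1R)-1-[(2R,4S,5S)-4-hydroxy-5-pentyltetrahydrofuran-2-yl]dec-9-en-1-yl octadecanoate
Conditions: HF·pyridine, pyridine/THF, 0 °C to rt
Reagents that add atoms: none
Why: Fluoride-mediated cleavage of the secondary silyl ether under mildly acidic, non-nucleophilic conditions should leave the stearate, the terminal alkene and all four stereocentres untouched and avoid acyl migration.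

**Compound list**

1 | (Z)-oct-2-en-1-ol | CCCCC/C=C\CO | starting material
2 | [(2R,3S)-3-pentyloxiran-2-yl]methanol | CCCCC[C@@H]1O[C@@H]1CO | intermediate
3 | trimethylsulfoxonium iodide | C[S+](C)(C)=O.[I-] | starting material
4 | dimethylsulfoxonium methylide | [CH2-][S+](C)(C)=O | intermediate
5 | (1S)-1-[(2S)-oxiran-2-yl]hexan-1-ol (present as its sodium alkoxide) | CCCCC[C@H](O)[C@@H]1CO1 | intermediate
6 | [(3S,4S)-3-hydroxy-4-oxidononyl]dimethylsulfoxonium (betaine) | CCCCC[C@H]([O-])[C@@H](O)CC[S+](C)(C)=O | intermediate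
7 | (2S,3S)-2-pentyltetrahydrofuran-3-ol | CCCCC[C@@H]1OCC[C@@H]1O | intermediate
8 | tert-butyldimethyl{[(2S,3S)-2-pentyltetrahydrofuran-3-yl]oxy}silane | CCCCC[C@@H]1OCC[C@@H]1O[Si](C)(C)C(C)(C)C | intermediate
9 | (4S,5S)-4-[(tert-butyldimethylsilyl)oxy]-5-pentyldihydrofuran-2(3H)-one | CCCCC[C@@H]1OC(=O)C[C@@H]1O[Si](C)(C)C(C)(C)C | intermediate
10 | 1,3-dithiane | C1CSCSC1 | starting material
11 | 2-lithio-1,3-dithiane | [Li]C1SCCCS1 | intermediate
12 | (4S,5S)-4-[(tert-butyldimethylsilyl)oxy]-2-(1,3-dithian-2-yl)-5-pentyltetrahydrofuran-2-ol (anomeric mixture) | CCCCC[C@@H]1OC(O)(C2SCCCS2)C[C@@H]1O[Si](C)(C)C(C)(C)C | intermediate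
13 | 2-[(2R,4S,5S)-4-[(tert-butyldimethylsilyl)oxy]-5-pentyltetrahydrofuran-2-yl]-1,3-dithiane | CCCCC[C@@H]1O[C@@H](C2SCCCS2)C[C@@H]1O[Si](C)(C)C(C)(C)C | intermediate
14 | (2R,4S,5S)-4-[(tert-butyldimethylsilyl)oxy]-5-pentyltetrahydrofuran-2-carbaldehyde | CCCCC[C@@H]1O[C@@H](C=O)C[C@@H]1O[Si](C)(C)C(C)(C)C | intermediate
15 | 9-bromonon-1-ene | C=CCCCCCCCBr | starting material
16 | non-8-en-1-ylmagnesium bromide | C=CCCCCCCC[Mg]Br | intermediate
17 | (1R)-1-[(2R,4S,5S)-4-[(tert-butyldimethylsilyl)oxy]-5-pentyltetrahydrofuran-2-yl]dec-9-en-1-ol | CCCCC[C@@H]1O[C@@H]([C@@H](CCCCCCCC=C)O)C[C@@H]1O[Si](C)(C)C(C)(C)C | intermediate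
18 | stearic acid | CCCCCCCCCCCCCCCCCC(=O)O | starting material
19 | (1R)-1-[(2R,4S,5S)-4-[(tert-butyldimethylsilyl)oxy]-5-pentyltetrahydrofuran-2-yl]dec-9-en-1-yl octadecanoate | CCCCC[C@@H]1O[C@@H]([C@@H](CCCCCCCC=C)OC(=O)CCCCCCCCCCCCCCCCC)C[C@@H]1O[Si](C)(C)C(C)(C)C | intermediate
20 | (1R)-1-[(2R,4S,5S)-4-hydroxy-5-pentyltetrahydrofuran-2-yl]dec-9-en-1-yl octadecanoate | C=CCCCCCCC[C@@H](OC(=O)CCCCCCCCCCCCCCCCC)[C@H]1C[C@H](O)[C@H](CCCCC)O1 | target

**Step count and risks**

Total step count: 10. Longest linear sequence: 10 steps (1 to 20).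

Steps most likely to fail:

1. Step 6. Ionisation next to the dithiane may be diverted by proton loss to a ketene dithioacetal or by sulfur migration, and hydride delivery may then lose its facial bias. Fallback: setting out from lactone 9, vinylmagnesium bromide (THF, −78 °C) should add once to give (4S,5S)-4-[(tert-butyldimethylsilyl)oxy]-2-ethenyl-5-pentyltetrahydrofuran-2-ol F1. Et3SiH/BF3·OEt2 reduction of its sulfur-free allylic oxocarbenium ion, under the same inside-attack control, should give tert-butyldimethyl{[(2S,3S,5R)-5-ethenyl-2-pentyltetrahydrofuran-3-yl]oxy}silane F2. Ozonolysis (O3, CH2Cl2, −78 °C) through the secondary ozonide F3, then PPh3, should deliver aldehyde 14, where the route is rejoined.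

2. Step 8. Incomplete chelation would erode facial selectivity at the aldehyde and give a mixture at C10. Fallback: setting out from aldehyde 14, reagent 16 is added in THF without additive. The resulting mixture of 17 and its C10 epimer, (1S)-1-[(2R,4S,5S)-4-[(tert-butyldimethylsilyl)oxy]-5-pentyltetrahydrofuran-2-yl]dec-9-en-1-ol F4, is oxidised with Dess–Martin periodinane to 1-[(2R,4S,5S)-4-[(tert-butyldimethylsilyl)oxy]-5-pentyltetrahydrofuran-2-yl]dec-9-en-1-one F5. Felkin–Anh reduction with LiBH(s-Bu)3 (THF, −78 °C), with the ring oxygen anti to the incoming hydride, should then give the threo alcohol 17, so C10 is set by hydride addition instead of by C–C bond formation.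

3. Step 4. C–H oxidation may compete at the C6 methine or at C7 next to the silyl ether, and over-oxidation may open the ring. Fallback: setting out from alcohol 7, acetylation (Ac2O, pyridine, DMAP) gives (2S,3S)-2-pentyltetrahydrofuran-3-yl acetate F6, whose electron-withdrawing ester deactivates the C6–H and C7–H bonds. RuCl3·xH2O/NaIO4 oxidation should then give (2S,3S)-5-oxo-2-pentyltetrahydrofuran-3-yl acetate F7. HCl in MeOH removes the acetate, and the lactone re-closes on concentration to give (4S,5S)-4-hydroxy-5-pentyldihydrofuran-2(3H)-one F8. TBSCl/imidazole returns lactone 9.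

**Further compounds**

F1 | step 6 | (4S,5S)-4-[(tert-butyldimethylsilyl)oxy]-2-ethenyl-5-pentyltetrahydrofuran-2-ol (anomeric mixture) | CCCCC[C@@H]1OC(O)(C=C)C[C@@H]1O[Si](C)(C)C(C)(C)C
F2 | step 6 | tert-butyldimethyl{[(2S,3S,5R)-5-ethenyl-2-pentyltetrahydrofuran-3-yl]oxy}silane | CCCCC[C@@H]1O[C@@H](C=C)C[C@@H]1O[Si](C)(C)C(C)(C)C
F3 | step 6 | secondary ozonide (1,2,4-trioxolane) of F2, mixture of epimers at the trioxolane carbon | CCCCC[C@@H]1O[C@@H](C2OCOO2)C[C@@H]1O[Si](C)(C)C(C)(C)C
F4 | step 8 | (1S)-1-[(2R,4S,5S)-4-[(tert-butyldimethylsilyl)oxy]-5-pentyltetrahydrofuran-2-yl]dec-9-en-1-ol | CCCCC[C@@H]1O[C@@H]([C@H](CCCCCCCC=C)O)C[C@@H]1O[Si](C)(C)C(C)(C)C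
F5 | step 8 | 1-[(2R,4S,5S)-4-[(tert-butyldimethylsilyl)oxy]-5-pentyltetrahydrofuran-2-yl]dec-9-en-1-one | CCCCC[C@@H]1O[C@@H](C(=O)CCCCCCCC=C)C[C@@H]1O[Si](C)(C)C(C)(C)C
F6 | step 4 | (2S,3S)-2-pentyltetrahydrofuran-3-yl acetate | CCCCC[C@@H]1OCC[C@@H]1OC(C)=O
F7 | step 4 | (2S,3S)-5-oxo-2-pentyltetrahydrofuran-3-yl acetate | CCCCC[C@@H]1OC(=O)C[C@@H]1OC(C)=O
F8 | step 4 | (4S,5S)-4-hydroxy-5-pentyldihydrofuran-2(3H)-one | CCCCC[C@@H]1OC(=O)C[C@@H]1O
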